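**Strategy.** Ring B is disconnected across C1'–C2' and C5'–C6'. It is a 1,2,3-trisubstituted benzene in which C1' (bonded to C2 of ring C) sits between C2'–OH and C6'–OMe, with C3'–C5' unsubstituted. A benzannulation of cyclobutenone with a methoxyalkyne already attached to chromone C2 builds this ring in one operation, takes the free 2'-phenol and the 6'-methyl ether from different atoms, and avoids any coupling at a doubly ortho-substituted aryl carbon. The precursor is 2-(methoxyethynyl)-7,8-dimethoxy-5,6-methylenedioxychromone, made by sulfone displacement on a chromone assembled from 2,3-dimethoxyphenol. The methylene acetal masks the 5,6-diol until the last step.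

Key step: step 12

Remark (assumption): the target is achiral, so no stereocentre has to be set; the transient racemic intermediates 8 and 19 are drawn without configuration.

Remark (design): 
- The acetylide is made from isolated methoxyacetylene, so that no amine or alkoxide competes for the sulfone.
- Ring A is C-acetylated before the catechol is bridged, so that the third hydroxyl is tied up by the carbonyl during methylenation.
- The methyl ynol ether has no β-hydrogen and should tolerate the annulation temperature.

**Step 1**
Reactants: 1 2,3-dimethoxyphenol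
Product: 2 2,3-dimethoxy-1,4-benzoquinone
Conditions: ON(SO3K)2 (Fremy's salt, 2.2 equiv), KH2PO4 buffer, H2O/acetone, 0 °C to rt
Reagents that add atoms: potassium nitrosodisulfonate, [K+].[K+].[O]N(S(=O)(=O)[O-])S(=O)(=O)[O-]
Why: Teuber oxidation, in which the nitroxyl radical abstracts the phenolic hydrogen and a second equivalent delivers oxygen to the free para position, should give the p-quinone.

**Step 2**
Reactants: 2 2,3-dimethoxy-1,4-benzoquinone
Product: 3 5,6-dimethoxybenzene-1,2,4-triyl triacetate
Conditions: Ac2O, H2SO4 (cat.), rt to 40 °C
Reagents that add atoms: acetic anhydride, CC(=O)OC(C)=O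
Why: Thiele–Winter acetoxylation, in which acid-activated conjugate addition of acetate occurs at the unsubstituted C5=C6 enedione (the methoxy-bearing carbons are deactivated vinylogous ester positions), followed by enolisation and O-acetylation.

**Step 3**
Reactants: 3 5,6-dimethoxybenzene-1,2,4-triyl triacetate
Product: 4 1-(2,3,6-trihydroxy-4,5-dimethoxyphenyl)ethan-1-one
Conditions: BF3·OEt2 (promoter), AcOH, 90 °C, Ar; then HCl, MeOH, reflux, Ar
Reagents that add atoms: none
Why: Fries rearrangement, a Lewis-acid-mediated O-to-C acetyl transfer into the only unsubstituted ring position (ortho to two oxygens), followed by acid methanolysis of the remaining O-acetates under argon to protect the hydroquinone.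

**Step 4**
Reactants: 4 1-(2,3,6-trihydroxy-4,5-dimethoxyphenyl)ethan-1-one
Product: 5 1-(5-hydroxy-6,7-dimethoxy-1,3-benzodioxol-4-yl)ethan-1-one
Conditions: CH2Br2 (1.3 equiv), Cs2CO3, degassed DMF, 80 °C, Ar
Reagents that add atoms: dibromomethane, BrCBr
Why: Catechol methylenation by double Williamson alkylation, in which only the vicinal 2- and 3-hydroxyls can close the five-membered acetal while the 6-hydroxyl is held in a hydrogen bond to the acetyl carbonyl.

**Step 5**
Reactants: 5 1-(5-hydroxy-6,7-dimethoxy-1,3-benzodioxol-4-yl)ethan-1-one
Product: 6 4-hydroxy-7,8-dimethoxy-5,6-methylenedioxy-2H-chromene-2-thione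
Conditions: KOtBu (3.5 equiv), CS2, THF, 0 °C to rt; then aq. HCl
Reagents that add atoms: carbon disulfide, S=C=S
Why: Claisen-type thioacylation of the ketone enolate by CS2, then attack of the phenoxide on the dithiocarboxylate with loss of hydrosulfide, the standard entry to 4-hydroxy-2H-chromene-2-thiones from 2'-hydroxyacetophenones.

**Step 6**
Reactants: 6 4-hydroxy-7,8-dimethoxy-5,6-methylenedioxy-2H-chromene-2-thione
Product: 7 7,8-dimethoxy-5,6-methylenedioxy-2-(methylsulfanyl)-4H-chromen-4-one
Conditions: MeI, K2CO3, acetone, rt to reflux
Reagents that add atoms: iodomethane, CI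
Why: S-alkylation of the ambident thioxo-enolate at its soft sulfur terminus should fix the 4-oxo (chromone) tautomer.

**Step 7**
Reactants: 7 7,8-dimethoxy-5,6-methylenedioxy-2-(methylsulfanyl)-4H-chromen-4-one
Product: 9 7,8-dimethoxy-5,6-methylenedioxy-2-(methylsulfonyl)-4H-chromen-4-one, via sulfoxide 8 (not isolated)
Conditions: mCPBA (2.3 equiv), CH2Cl2, 0 °C to rt
Reagents that add atoms: 3-chloroperoxybenzoic acid, OOC(=O)c1cccc(Cl)c1
Why: Peracid oxidation of the sulfide through the sulfoxide to the sulfone, with the electron-poor C2=C3 bond and the aryl ethers expected to be left alone at this temperature.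

**Step 8**
Reactants: 10 chloroacetaldehyde dimethyl acetal
Product: 12 methoxyacetylene (methoxyethyne), via sodium methoxyacetylide 11 (not isolated)
Conditions: NaNH2 (3 equiv), liq. NH3, −33 °C; evaporate NH3; cold aq. NaCl; distil into a −78 °C trap
Reagents that add atoms: none
Why: Twofold amide-induced β-elimination (loss of methanol, then of HCl) gives the alkynyl ether, which is held as its sodium acetylide until it is protonated and distilled.

**Step 9**
Reactants: 9 7,8-dimethoxy-5,6-methylenedioxy-2-(methylsulfonyl)-4H-chromen-4-one; 12 methoxyacetylene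
Product: 14 2-(methoxyethynyl)-7,8-dimethoxy-5,6-methylenedioxy-4H-chromen-4-one, via lithium methoxyacetylide 13 (not isolated)
Conditions: 12, n-BuLi (1.1 equiv), THF, −78 °C; cannulate into 9, THF, −78 °C; aq. NH4Cl; chromatography on Et3N-deactivated silica
Reagents that add atoms: none
Why: Addition–elimination (nucleophilic vinylic substitution) at C2 of the 2-sulfonylchromone, a vinylogous acyl carbon activated by ring oxygen and sulfonyl group, whereas C4 is a deactivated vinylogous ester carbonyl shielded by the peri O5, so the acetylide should add at C2 and the resulting C4 enolate should expel methanesulfinate.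

**Step 10**
Reactants: 15 3-oxocyclobutane-1-carboxylic acid
Product: 16 3-bromocyclobutan-1-one
Conditions: HgO, Br2, MgSO4, CH2Cl2, reflux
Reagents that add atoms: bromine, BrBr
Why: Hunsdiecker bromodecarboxylation (Cristol–Firth variant), in which the acyl hypobromite formed from the mercury carboxylate loses CO2 and the cyclobutyl radical is capped by bromine.

**Step 11**
Reactants: 16 3-bromocyclobutan-1-one
Product: 17 cyclobut-2-en-1-one
Conditions: n-Bu3N, neat, rt, reduced pressure, product collected at −78 °C and kept as a cold toluene solution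
Reagents that add atoms: none
Why: E1cB dehydrobromination of the β-bromo ketone, with the non-volatile amine and its salt staying behind while the volatile enone distils.

**Step 12**
Reactants: 14 2-(methoxyethynyl)-7,8-dimethoxy-5,6-methylenedioxy-4H-chromen-4-one; 17 cyclobut-2-en-1-one
Product: 22 2'-hydroxy-7,8,6'-trimethoxy-5,6-methylenedioxyflavone, via vinylketene 18 (not isolated), via 4-vinylcyclobutenone adduct 19 (not isolated), via dienylketene 20 (not isolated), via cyclohexa-2,4-dienone tautomer 21 (not isolated)
Conditions: 17 (3 equiv, in three portions as a cold toluene solution), toluene, sealed tube, Ar, 80 °C then 110 °C; then K2CO3 (cat.), MeOH, rt (returns any O-acylated product to the phenol)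
Reagents that add atoms: none
Why: Proposed new method: heating opens cyclobutenone 17 by 4-electron electrocyclic ring opening to vinylketene 18, whose carbonyl carbon (future C2') is attacked by the alkyne carbon bound to chromone C2 (future C1') while the ketene α-carbon (C5') bonds to the methoxy-bearing carbon (C6'), giving the 4-vinylcyclobutenone 19 in a regioselective [2+2] cycloaddition. A second 4-electron opening of 19 gives dienylketene 20, which closes ring B by a thermal disrotatory 6-electron electrocyclisation (restoring the C2'–C3' bond severed in the first opening) to dienone 21, and enolisation gives the phenol. The closest known reaction type is the Danheiser benzannulation of cyclobutenones with alkoxyalkynes, which yields 3-alkoxyphenols bearing the alkyne substituent between the two oxygens but has not been shown for an alkynyl ether conjugated to a chromone. No stereocentre survives, since 19 is racemic and transient and the product is planar. The step needs the [2+2] regiochemistry, secured by the methoxy group, which keeps the chromone-bound carbon the nucleophilic terminus of the ynol ether although the vinylogous ester of ring C drains electron density and slows the addition (hence excess 17 and the higher final temperature), and it needs chemoselectivity over the electron-poor C2=C3 bond of the chromone, which ketenes do not attack. Because the ketene oxygen becomes the 2'-OH and the alkyne oxygen remains the 6'-OMe, the two ortho oxygens are distinguished by origin, and the methyl ynol ether has no β-hydrogen through which it could fragment on heating.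

**Step 13**
Reactants: 22 2'-hydroxy-7,8,6'-trimethoxy-5,6-methylenedioxyflavone
Product: 24 5,6,2'-trihydroxy-7,8,6'-trimethoxyflavone, via chloromethyl ether borate 23 (not isolated)
Conditions: BCl3 (3.5 equiv), CH2Cl2, −78 to 0 °C; then aq. HCl, THF, rt
Reagents that add atoms: none
Why: Lewis-acid cleavage of the methylene acetal, in which BCl3 held between the C4 carbonyl and O5 opens an O–CH2 bond to an aryl chloromethyl ether that hydrolyses with loss of formaldehyde, while the methyl ethers at C7, C8 and C6', none of them peri to the carbonyl, should remain.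

**Compound list**

1 | 2,3-dimethoxyphenol | COc1cccc(O)c1OC | starting material
2 | 2,3-dimethoxy-1,4-benzoquinone | COC1=C(OC)C(=O)C=CC1=O | intermediate
3 | 5,6-dimethoxybenzene-1,2,4-triyl triacetate | COc1c(OC)c(OC(C)=O)c(OC(C)=O)cc1OC(C)=O | intermediate
4 | 1-(2,3,6-trihydroxy-4,5-dimethoxyphenyl)ethan-1-one | CC(=O)c1c(O)c(O)c(OC)c(OC)c1O | intermediate
5 | 1-(5-hydroxy-6,7-dimethoxy-1,3-benzodioxol-4-yl)ethan-1-one | CC(=O)c1c(O)c(OC)c(OC)c2OCOc12 | intermediate
6 | 4-hydroxy-7,8-dimethoxy-5,6-methylenedioxy-2H-chromene-2-thione | S=c1cc(O)c2c3OCOc3c(OC)c(OC)c2o1 | intermediate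
7 | 7,8-dimethoxy-5,6-methylenedioxy-2-(methylsulfanyl)-4H-chromen-4-one | CSc1cc(=O)c2c3OCOc3c(OC)c(OC)c2o1 | intermediate
8 | 7,8-dimethoxy-5,6-methylenedioxy-2-(methylsulfinyl)-4H-chromen-4-one (racemic at sulfur) | CS(=O)c1cc(=O)c2c3OCOc3c(OC)c(OC)c2o1 | intermediate (not isolated)
9 | 7,8-dimethoxy-5,6-methylenedioxy-2-(methylsulfonyl)-4H-chromen-4-one | CS(=O)(=O)c1cc(=O)c2c3OCOc3c(OC)c(OC)c2o1 | intermediate
10 | chloroacetaldehyde dimethyl acetal | COC(CCl)OC | starting material
11 | sodium methoxyacetylide | [Na+].[C-]#COC | intermediate (not isolated)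
12 | methoxyacetylene | COC#C | intermediate
13 | lithium methoxyacetylide | [Li]C#COC | intermediate (not isolated)
14 | 2-(methoxyethynyl)-7,8-dimethoxy-5,6-methylenedioxy-4H-chromen-4-one | COC#Cc1cc(=O)c2c3OCOc3c(OC)c(OC)c2o1 | intermediate
15 | 3-oxocyclobutane-1-carboxylic acid | O=C1CC(C(=O)O)C1 | starting material
16 | 3-bromocyclobutan-1-one | O=C1CC(Br)C1 | intermediate
17 | cyclobut-2-en-1-one | O=C1CC=C1 | intermediate
18 | vinylketene (buta-1,3-dien-1-one) | C=CC=C=O | intermediate (not isolated)
19 | 2-(7,8-dimethoxy-5,6-methylenedioxy-4-oxo-4H-chromen-2-yl)-3-methoxy-4-vinylcyclobut-2-en-1-one (racemic) | COC1=C(C(=O)C1C=C)c1cc(=O)c2c3OCOc3c(OC)c(OC)c2o1 | intermediate (not isolated)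
20 | (3E)-2-(7,8-dimethoxy-5,6-methylenedioxy-4-oxo-4H-chromen-2-yl)-3-methoxyhexa-1,3,5-trien-1-one (ketene carbon and vinyl group cis across C3=C4) | C=C/C=C(OC)\C(=C=O)c1cc(=O)c2c3OCOc3c(OC)c(OC)c2o1 | intermediate (not isolated)
21 | 2-(7,8-dimethoxy-5,6-methylenedioxy-4-oxo-4H-chromen-2-yl)-3-methoxycyclohexa-2,4-dien-1-one | COC1=C(C(=O)CC=C1)c1cc(=O)c2c3OCOc3c(OC)c(OC)c2o1 | intermediate (not isolated)
22 | 2'-hydroxy-7,8,6'-trimethoxy-5,6-methylenedioxyflavone | COc1cccc(O)c1-c1cc(=O)c2c3OCOc3c(OC)c(OC)c2o1 | intermediate
23 | 6-(chloromethoxy)-5,2'-bis(dichloroboryloxy)-7,8,6'-trimethoxyflavone | COc1cccc(OB(Cl)Cl)c1-c1cc(=O)c2c(OB(Cl)Cl)c(OCCl)c(OC)c(OC)c2o1 | intermediate (not isolated)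
24 | 5,6,2'-trihydroxy-7,8,6'-trimethoxyflavone | COc1cccc(O)c1-c1cc(=O)c2c(O)c(O)c(OC)c(OC)c2o1 | target

**Totals**

Total step count: 13. Longest linear sequence: 10 steps (steps 1–7, 9, 12, 13, from 2,3-dimethoxyphenol).

**Steps most likely to fail**

1. Step 12 (proposed new method). The [2+2] addition to the push–pull alkyne may be too slow, so that vinylketene oligomerisation and cyclobutenone polymerisation outrun it, or the polarity of the addition may be diverted through the chromone. Fallback by known chemistry, setting out from 5 and returning at 22: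
   - Commercial 2-hydroxy-6-methoxybenzaldehyde is O-benzylated (BnBr, K2CO3, DMF) to 2-(benzyloxy)-6-methoxybenzaldehyde F1.
   - Claisen–Schmidt condensation of 5 with F1 (KOH, EtOH, rt) gives (E)-3-[2-(benzyloxy)-6-methoxyphenyl]-1-(5-hydroxy-6,7-dimethoxy-1,3-benzodioxol-4-yl)prop-2-en-1-one F2.
   - Oxidative cyclisation (I2 cat., DMSO, 120 °C) gives 2'-(benzyloxy)-7,8,6'-trimethoxy-5,6-methylenedioxyflavone F3.
   - Hydrogenolysis (H2, Pd/C, EtOAc) frees the 2'-phenol and gives 22.
   
   Ring B then comes from a preformed arene whose two oxygens are already differentiated.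

2. Step 9. The acetylide may add 1,2 to the C4 carbonyl, may deprotonate the methylsulfonyl group, or may add a second time to the electron-poor product alkyne. Fallback, setting out from 7 (skipping step 7) and returning at 14:
   - Lithium methoxyacetylide 13 is quenched with Bu3SnCl to give tributyl(methoxyethynyl)stannane F4.
   - F4 is cross-coupled with sulfide 7 under Liebeskind–Srogl-type thioether–stannane conditions: Pd(PPh3)4 (cat., zerovalent palladium), copper thiophene-2-carboxylate Cu(O2CC4H3S) (monovalent copper, stoichiometric), THF, 50 °C.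
   
   The C–C bond then forms by transmetalation at palladium and no basic carbanion meets the chromone.

3. Step 3. Acetyl migration into a position flanked by two oxygen substituents may stay incomplete, or Lewis-acid O-demethylation and air oxidation of the hydroquinone may take over during the hot stage. Fallback, setting out from 3 and returning at 5 (bypassing 4 and step 4):
   - Acid methanolysis (HCl, MeOH, Ar) gives 5,6-dimethoxybenzene-1,2,4-triol F5.
   - Methylenation of the catechol (CH2Br2, CsF, DMF, Ar) gives 6,7-dimethoxy-1,3-benzodioxol-5-ol F6.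
   - Friedel–Crafts ortho-acetylation of this monophenol at its only free position (Ac2O, BF3·OEt2, 80 °C) gives 5.
   
   This order is kept as the fallback because it exposes a free third hydroxyl during methylenation.

**Further compounds**

F1 | step 12 | 2-(benzyloxy)-6-methoxybenzaldehyde | COc1cccc(OCc2ccccc2)c1C=O
F2 | step 12 | (E)-3-[2-(benzyloxy)-6-methoxyphenyl]-1-(5-hydroxy-6,7-dimethoxy-1,3-benzodioxol-4-yl)prop-2-en-1-one | COc1cccc(OCc2ccccc2)c1/C=C/C(=O)c1c(O)c(OC)c(OC)c2OCOc12
F3 | step 12 | 2'-(benzyloxy)-7,8,6'-trimethoxy-5,6-methylenedioxyflavone | COc1cccc(OCc2ccccc2)c1-c1cc(=O)c2c3OCOc3c(OC)c(OC)c2o1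
F4 | step 9 | tributyl(methoxyethynyl)stannane | CCCC[Sn](CCCC)(CCCC)C#COC
F5 | step 3 | 5,6-dimethoxybenzene-1,2,4-triol | COc1c(OC)c(O)c(O)cc1O
F6 | step 3 | 6,7-dimethoxy-1,3-benzodioxol-5-ol | COc1c(O)cc2OCOc2c1OC
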